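The pitfall, said the chair in opening, is to see target feeding its own formation and expect target to win.

all flasks: starting material 0.13 M; protic impurity 0.0130 M; time 5.0 h
- Sunday's: temperature 5 °C
- Monday's: temperature 30 °C
- Wednesday's: temperature 55 °C

- which of these there is most of at the end, counted by the starting material in it, Sunday's (side product / target / starting material)
- which of these there is most of at the end, counted by the starting material in it, Monday's (side product / target / starting material)
- which of these there is most of at the end, counted by the starting material in it, Wednesday's (side product / target / starting material)
- how much there is at the end of the one of these that leads, in percent of the starting material charged: Sunday's
- how much there is at the end of the one of these that leads, in percent of the starting material charged: Monday's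
- how much there is at the end of the one of these that leads, in percent of the starting material charged: Wednesday's

- percent here means starting material units held: one side product counts as two
- a step written with two of one species runs at k times the square of its concentration and takes two of it each time
- the constants hold at 5 °C; other temperatures follow from the activation energies

    starting material + 2 target → 3 target (k1 = 1.8 /M²/min, Ea1 = 44.0 kJ/mol)
    starting material → target (k2 = 0.0021 /min, Ea2 = 86.0 kJ/mol)
    starting material + protic impurity → quenched substrate (k3 = 0.75 /M/min, Ea3 = 62.0 kJ/mol)
    starting material + target → side product (k4 = 0.10 /M/min, Ea4 = 72.0 kJ/mol)
    (constants at 5 °C)

The first speaker dealt with the protic impurity. In Sunday's flask its half-life against the charged starting material is 7.11 min, shorter than the run. She therefore booked 10.0% of the charge as quenched substrate in each flask, leaving 90.0% to share out.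

The second speaker proposed one measure. The uncatalysed step makes target at k2[starting material], and the side-product step removes it at k4[starting material][target]. Since [starting material] stands in both, they balance at [target] = k2/k4, a quasi-steady state. He called this, as a share of the starting material charged, the balance level: 16.2% on Sunday's, 26.6% on Monday's and 40.6% on Wednesday's.

A third member objected that autocatalysis was missing. At the level, k1[target]² adds 37.8% to k2 on Sunday's and 15.0% on Wednesday's. The meeting minuted this as a correction that raises the level, and set it aside.

For Sunday's, target's half-life by the side-product step, with the other concentrations as charged, is 0.89 h, shorter than the run, though it lengthens as starting material falls. The meeting assumed, as an estimate, that target stands at the level throughout Sunday's run; on that assumption the side-product step consumes starting material as fast as the uncatalysed one, and the material decays with a constant of 0.00420 /min. That leaves 25.5%, with 48.3% for side product. On Monday's the uncatalysed half-life is 15.4 min, far shorter than the run, so side product takes 63.4%. On Wednesday's target may fall short of its level, so 49.4% was minuted as a floor for side product, not a value. Side product leads in each flask.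

The forecast gave side product at 48%, 64% and 57%, from Sunday's to Wednesday's: “Side product therefore leads in all three runs”.

The simulation gives side product at 46.9%, 63.9% and 57.2%. Target ends at 18.6% on Sunday's, above the level, at 26.1% on Monday's, and at 32.8% on Wednesday's, below it. Sunday's keeps 24.6% of its starting material.

Take a flask like Wednesday's but charged with 0.033 M of starting material. Its balance level in concentration is unchanged, 0.0528 M, which exceeds the whole charge. Target therefore stays below the level, and the side-product step runs slower than the uncatalysed one throughout. The impurity also stands at 0.394 equiv. This neighbouring flask ends with target at 50.1%, side product at 19.8%, and quenched substrate at 30.1%.

All constants were chosen freely; the rest is arithmetic.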